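## Structural features

The target (21) is an achiral, linear chain of four benzene rings held together by three diaryl ether oxygens. Ring A is a 2,4,6-trihydroxyphenyl unit with its ether on A4. Ring B has the ether to ring A on B1, hydroxyls on B3 and B4, and the ether to ring C on B5. Ring C has the ether to ring B on C1, hydroxyls on C2, C4 and C6, hydrogen on C3, and the ether to ring D on C5. Ring D is a 3,4,5-trihydroxyphenyl unit. There is no stereocentre; the only chiral compounds on the way are racemic cyclobutenones whose stereocentre vanishes on aromatisation. The eleven free phenols oxidise readily in air and in base, above all the three adjacent hydroxyls of ring D, the catechol of ring B and the hydroxyhydroquinone-like ring C, so they stay masked until the last step. The ether oxygens on A4, C1 and C5 each sit between two oxygen-bearing carbons, so every ether bond on rings A and C is hindered. The real difficulty is ring C, which carries five oxygens and two different aryloxy groups (ring B on C1, ring D on C5) that must be placed unambiguously. Ring B poses a smaller problem of the same kind, because B1 and B5 are not equivalent. The key step uses the fact that C4, C5, C6 and C1 are four contiguous oxygenated carbons, as in a squaric acid derivative, while C2 (oxygenated) and C3 (the only C–H) match a 1-alkoxyvinyl unit.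

## Logic of the disconnections

21 is traced back to 20 by cutting the eleven O–CH3 bonds. Methyl is the one protecting group that survives an organolithium, 110 °C, copper/base couplings and a peracid, so every earlier intermediate is stable and chromatographable. The demand on the forward step is an exhaustive Lewis-acid dealkylation that leaves the three diaryl ether links intact.

20 is cut at the bond between the ether oxygen and A4, giving 18 and 19. Ring A then enters as a purchasable aryl iodide, and the nucleophilic oxygen (on B1) has no ortho substituent. The forward step must arylate with a doubly ortho-substituted, electron-rich iodide; no other halide is present at that stage.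

18 is traced back to 16 (through 17) by replacing the B1–O bond with a B1–CHO bond. The formyl group is a masked hydroxyl, it activates the ring B bromide used one step earlier, and it removes any chance of self-coupling of a bromophenol. The forward oxidation needs aryl rather than hydride migration, which the methoxy group para to the formyl group (B4) supports.

16 is cut at the bond between the C1 oxygen and B5, giving 14 and 15. This separates the ring C/ring D phenol from a purchasable ring B piece. The most hindered nucleophile of the route therefore meets the smallest and most activated electrophile. The demand is O-arylation of a phenol flanked by two methoxy groups.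

14 goes back to 13 and then to 12 by two protecting-group changes: the C1–OH returns to a silyl ether and the C4–OMe to a free hydroxyl. The two para oxygens of ring C are thus distinguished by their origin, not by a selective reaction on a hydroquinone. The silyl ether must survive the methylation, and fluoride must cleave it without touching anything else.

12 is disconnected to 9 (through 11 and 10) by cutting the C3–C4 bond of ring C and restoring the sigma bond of a four-membered ring. The penta-oxygenated arene is thereby reduced to a squarate-derived cyclobutenone that already holds ring D on the correct oxygen. The forward step needs ring opening with the silyloxy group turning outward, and ring closure that outruns every other reaction of the ketene.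

9 is cut at the bond between the carbinol carbon (future C1) and the vinyl carbon (future C2), and at the O–Si bond, giving 5 and 6 (through 7 and 8). The forward step must add to one of two carbonyls of 5 selectively, namely the one next to the methoxy-bearing carbon.

5 is cut at its two vinylic C–O bonds, leading through 4 to 2, 3 and methanol; 2 comes from 1. The order of the two substitutions matters: chloride must be the leaving group each time, so that the alkoxy and aryloxy groups do not scramble.

## Other disconnections considered

Alternative 1: The cut is the A4–A5 bond of ring A, which is then made last from a pyrone.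
- **Forward step:** The pyranone A2 (4-methoxy-6-(aryloxymethyl)-2H-pyran-2-one carrying rings B, C and D) is heated with NaOMe in methanol. Methoxide opens the lactone, the carbon next to the aryloxy group attacks the ester carbonyl, and aromatisation should give the nona-O-methyl ether A1 with A3–OH and A5–OH free.
- **In favour:** The hindered ether on A4 is formed as an alkyl aryl ether by SN2 from 18 and the bromomethylpyrone A3, and two hydroxyls of the target emerge unprotected.
- **Against:** The carbanion required is the less acidic one of the opened chain. Hot methoxide offers other Claisen and retro-Claisen paths. Ring C, the hardest ring, is not addressed at all, so A2 still depends on a route to 18.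
- **Comparison:** On structure it solves ring A only and complements the chosen plan. On mechanism it is the better at the ring A ether, because it needs no copper coupling with a doubly ortho-substituted halide. On step economy it is slightly worse, with two steps (alkylation, ring transformation) in place of step 9.

Alternative 2: The cuts are B2–B3 and B1–B6 of ring B, which is assembled between two halves.
- **Forward step:** Heating the cyclobutenone A5 (4-methoxy-3-aryloxycyclobut-2-en-1-one carrying rings C and D, racemic) with the ethynyl ether A6 of ring A should give the phenol A4 in a Danheiser benzannulation: 4π opening, [2+2] addition to the alkyne, second 4π opening and 6π closure.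
- **Correction:** A4 has B3–OH free and carries ten methyl ethers (three each on rings A, C and D, one on ring B), so it is a deca-O-methyl ether.
- **In favour:** The union is convergent, both ether oxygens of ring B are in place before ring B exists, and the regiochemistry follows from the polarity of the ynol ether.
- **Against:** A5 can only be made from 14, so ring C must be built first in any case. A6 is an acid-sensitive aryl ynol ether of a hindered, electron-rich ring and needs its own multistep preparation. Benzannulations with an aryloxyacetylene and a 4-alkoxycyclobutenone are poorly charted.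
- **Comparison:** On mechanism it shares the electrocyclic logic of the chosen plan. On structure it is the better for convergence and for avoiding the hindered coupling of step 7. On step economy it is roughly equal at best, because two bespoke partners replace two purchasable ones and the strained-ring chemistry moves to the most valuable intermediates.

Alternative 3: The cuts are three C–O bonds (A1, C2, C4), traced back to three C–CHO bonds.
- **Forward step:** The trialdehyde A8 is treated with mCPBA and then K2CO3 in methanol, which should give the octa-O-methyl triol A7 by three Dakin-type aryl migrations.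
- **In favour:** Every ether carbon of rings A and C in A8 is ortho or para to a formyl group, so the hindered ethers could be made by metal-free nucleophilic aromatic substitution. The three hydroxyls revealed are free in the target.
- **Against:** Ring C with two formyl groups is electron-poor, so hydride migration to carboxylic acids competes in the first oxidation. The rings become more electron-rich with each oxidation and invite over-oxidation to quinones. A ring C core with two equivalent leaving groups would have to be desymmetrised with two different phenols.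
- **Comparison:** On step economy it is probably the better of the two, being short and convergent. On mechanism it is the equal of the chosen plan for ether formation, but it asks one reagent for three oxidations where the chosen plan uses the same reaction once, on ring B. On structure it depends on a pre-formed hexasubstituted benzene and does not build ring C.

Key step: step 4

Remark: the carbinol oxygen of the cyclobutenone is carried as its tert-butyldimethylsilyl ether, so that the ring expansion gives the two para oxygens of ring C already differentiated (no selective benzylation of a hydroquinone); the bonds formed, the ring closed and the skeletons of precursor and product are unchanged.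

## Route

Step 1
Reactants: 1 squaric acid
Product: 2 squaryl dichloride (3,4-dichlorocyclobut-3-ene-1,2-dione)
Conditions: (COCl)2, DMF (cat.), ClCH2CH2Cl, 50 °C
Reagents that add atoms: oxalyl chloride, ClC(=O)C(=O)Cl
Why: A vinylogous carboxylic acid is converted into its acid chloride by chloroiminium (Vilsmeier-type) activation; this is the standard preparation of 2.

Step 2
Reactants: 2 squaryl dichloride; 3 3,4,5-trimethoxyphenol
Product: 5 3-methoxy-4-(3,4,5-trimethoxyphenoxy)cyclobut-3-ene-1,2-dione, via 3-chloro-4-methoxycyclobut-3-ene-1,2-dione 4 (not isolated)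
Conditions: MeOH (1.0 equiv), CH2Cl2, −20 °C → rt, N2 purge; then 3, iPr2NEt, CH2Cl2, −78 → 0 °C
Reagents that add atoms: methanol, CO
Why: Two successive addition–elimination reactions (vinylogous acyl substitution) are run in the order that makes chloride the leaving group each time; the first substitution deactivates the ring enough to stop at 4, and the phenoxide then displaces the remaining chloride without exchanging the methoxy group.

Step 3
Reactants: 5 3-methoxy-4-(3,4,5-trimethoxyphenoxy)cyclobut-3-ene-1,2-dione; 6 methyl vinyl ether
Product: 9 4-[(tert-butyldimethylsilyl)oxy]-3-methoxy-4-(1-methoxyvinyl)-2-(3,4,5-trimethoxyphenoxy)cyclobut-2-en-1-one (racemic), via 1-methoxyvinyllithium 7 (not isolated), via lithium alkoxide adduct 8 (not isolated)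
Conditions: 6, t-BuLi, THF, −78 → 0 °C; then 5, THF, −78 °C; then TBSOTf, −78 → −30 °C
Reagents that add atoms: tert-butyldimethylsilyl trifluoromethanesulfonate, CC(C)(C)[Si](C)(C)OS(=O)(=O)C(F)(F)F
Why: This is a 1,2-addition of an α-alkoxyvinyllithium to a squarate ester followed by O-silylation of the lithium alkoxide; the carbonyl next to the methoxy-bearing carbon is attacked because its vinylogous donor is the weaker aryloxy group and its neighbour is the smaller substituent. The new stereocentre forms as a racemate and is erased in step 4.

Step 4
Reactants: 9 4-[(tert-butyldimethylsilyl)oxy]-3-methoxy-4-(1-methoxyvinyl)-2-(3,4,5-trimethoxyphenoxy)cyclobut-2-en-1-one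
Product: 12 4-[(tert-butyldimethylsilyl)oxy]-3,5-dimethoxy-2-(3,4,5-trimethoxyphenoxy)phenol, via (3Z)-dienylketene 10 (not isolated), via cyclohexa-2,4-dienone 11 (not isolated)
Conditions: PhMe (0.02 M, degassed), 110 °C, Ar
Reagents that add atoms: none
Why: Thermal conrotatory 4π opening of the cyclobutenone breaks the bond between the carbonyl carbon and the silyloxy carbon and gives the dienylketene 10. A thermally allowed disrotatory 6π electrocyclisation then joins the ketene carbon to the CH2 terminus of the methoxyvinyl group (ring C bond C3–C4) to give 11, which enolises to the phenol 12. The closest known reaction is the Moore rearrangement of squarate-derived 4-alkenyl-4-hydroxy- or 4-silyloxycyclobutenones. The one ring formed is the six-membered carbocycle, closed by 6π electrocyclisation and made irreversible by aromatisation. No stereocentre is created, and the racemic centre of 9 becomes sp2. The step needs torquoselectivity: the silyloxy donor should rotate outward, which turns the vinyl group toward the ketene, and the unproductive geometry can only reclose to 9 and try again. It also needs the closure to beat other ketene reactions; the capped carbinol oxygen cannot lactonise onto the ketene and high dilution disfavours intermolecular capture. The four squarate carbons become C4, C5, C6 and C1 and the vinyl carbons C2 and C3, so the free hydroxyl is on C4 and the silyl ether on C1.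

Step 5
Reactants: 12 4-[(tert-butyldimethylsilyl)oxy]-3,5-dimethoxy-2-(3,4,5-trimethoxyphenoxy)phenol
Product: 13 tert-butyl(dimethyl)[2,4,6-trimethoxy-3-(3,4,5-trimethoxyphenoxy)phenoxy]silane
Conditions: MeI, K2CO3, acetone, rt, Ar
Reagents that add atoms: iodomethane, CI
Why: Williamson methylation of the only free phenol (C4–OH); the aryl silyl ether, shielded by two ortho methoxy groups, should survive anhydrous carbonate.

Step 6
Reactants: 13 tert-butyl(dimethyl)[2,4,6-trimethoxy-3-(3,4,5-trimethoxyphenoxy)phenoxy]silane
Product: 14 2,4,6-trimethoxy-3-(3,4,5-trimethoxyphenoxy)phenol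
Conditions: TBAF, AcOH, THF, 0 °C
Reagents that add atoms: none
Why: Fluoride-driven cleavage of the Si–O bond frees the C1 hydroxyl; the acetic acid buffer keeps the electron-rich phenol protonated and limits aerial oxidation.

Step 7
Reactants: 14 2,4,6-trimethoxy-3-(3,4,5-trimethoxyphenoxy)phenol; 15 3-bromo-4,5-dimethoxybenzaldehyde
Product: 16 3,4-dimethoxy-5-[2,4,6-trimethoxy-3-(3,4,5-trimethoxyphenoxy)phenoxy]benzaldehyde
Conditions: CuI (20 mol %), picolinic acid (40 mol %), K3PO4, DMSO, 100 °C, Ar
Reagents that add atoms: none
Why: Ullmann-type copper-catalysed O-arylation with a ligand system suited to ortho-disubstituted phenols; the formyl group makes the bromide more reactive than an all-alkoxy arene and is the latent B1 oxygen.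

Step 8
Reactants: 16 3,4-dimethoxy-5-[2,4,6-trimethoxy-3-(3,4,5-trimethoxyphenoxy)phenoxy]benzaldehyde
Product: 18 3,4-dimethoxy-5-[2,4,6-trimethoxy-3-(3,4,5-trimethoxyphenoxy)phenoxy]phenol, via aryl formate 17 (not isolated)
Conditions: mCPBA, CH2Cl2, 0 °C → rt; aq. Na2SO3/NaHCO3 wash; then K2CO3 (cat.), MeOH, rt
Reagents that add atoms: 3-chloroperbenzoic acid, OOC(=O)c1cccc(Cl)c1
Why: Baeyer–Villiger (Dakin-type) oxidation of an electron-rich benzaldehyde; aryl migration is favoured by the para methoxy group on B4, and methanolysis of the formate frees B1–OH.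

Step 9
Reactants: 18 3,4-dimethoxy-5-[2,4,6-trimethoxy-3-(3,4,5-trimethoxyphenoxy)phenoxy]phenol; 19 2-iodo-1,3,5-trimethoxybenzene
Product: 20 1,3,5-trimethoxy-2-{3,4-dimethoxy-5-[2,4,6-trimethoxy-3-(3,4,5-trimethoxyphenoxy)phenoxy]phenoxy}benzene (undeca-O-methyl ether of the target)
Conditions: 19 (2 equiv), CuI (20 mol %), picolinic acid (40 mol %), K3PO4, DMSO, 100 °C, Ar
Reagents that add atoms: none
Why: Ullmann-type O-arylation in which the phenol is unhindered (hydrogens on B2 and B6) and the iodide is the only halide present, so no self-coupling can occur.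

Step 10
Reactants: 20 undeca-O-methyl ether of the target
Product: 21 2-{3,4-dihydroxy-5-[2,4,6-trihydroxy-3-(3,4,5-trihydroxyphenoxy)phenoxy]phenoxy}benzene-1,3,5-triol (CNP0214481.0)
Conditions: BBr3 (ca. 25 equiv), CH2Cl2, −78 °C → rt, Ar; then ice-water
Reagents that add atoms: none
Why: Lewis-acid cleavage of aryl methyl ethers (boron coordinates the oxygen, bromide attacks the methyl group in an SN2 step); diaryl ether C–O bonds are not attacked, and the acidic, oxygen-free work-up protects the free polyphenol.

## Compound list

1 | squaric acid (3,4-dihydroxycyclobut-3-ene-1,2-dione) | O=C1C(O)=C(O)C1=O | starting material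
2 | squaryl dichloride (3,4-dichlorocyclobut-3-ene-1,2-dione) | O=C1C(Cl)=C(Cl)C1=O | intermediate
3 | 3,4,5-trimethoxyphenol | COc1cc(O)cc(OC)c1OC | starting material
4 | 3-chloro-4-methoxycyclobut-3-ene-1,2-dione (not isolated) | COC1=C(Cl)C(=O)C1=O | intermediate
5 | 3-methoxy-4-(3,4,5-trimethoxyphenoxy)cyclobut-3-ene-1,2-dione | COC1=C(Oc2cc(OC)c(OC)c(OC)c2)C(=O)C1=O | intermediate
6 | methyl vinyl ether | COC=C | starting material
7 | 1-methoxyvinyllithium (not isolated) | [Li]C(=C)OC | intermediate
8 | lithium 2-methoxy-1-(1-methoxyvinyl)-4-oxo-3-(3,4,5-trimethoxyphenoxy)cyclobut-2-en-1-olate (racemic, not isolated) | COC(=C)C1([O-])C(OC)=C(Oc2cc(OC)c(OC)c(OC)c2)C1=O.[Li+] | intermediate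
9 | 4-[(tert-butyldimethylsilyl)oxy]-3-methoxy-4-(1-methoxyvinyl)-2-(3,4,5-trimethoxyphenoxy)cyclobut-2-en-1-one (racemic) | COC(=C)C1(O[Si](C)(C)C(C)(C)C)C(OC)=C(Oc2cc(OC)c(OC)c(OC)c2)C1=O | intermediate
10 | (3Z)-4-[(tert-butyldimethylsilyl)oxy]-3,5-dimethoxy-2-(3,4,5-trimethoxyphenoxy)hexa-1,3,5-trien-1-one (dienylketene, not isolated) | O=C=C(Oc1cc(OC)c(OC)c(OC)c1)/C(OC)=C(\C(OC)=C)O[Si](C)(C)C(C)(C)C | intermediate
11 | 4-[(tert-butyldimethylsilyl)oxy]-3,5-dimethoxy-2-(3,4,5-trimethoxyphenoxy)cyclohexa-2,4-dien-1-one (not isolated) | O=C1CC(OC)=C(O[Si](C)(C)C(C)(C)C)C(OC)=C1Oc1cc(OC)c(OC)c(OC)c1 | intermediate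
12 | 4-[(tert-butyldimethylsilyl)oxy]-3,5-dimethoxy-2-(3,4,5-trimethoxyphenoxy)phenol | COc1cc(O)c(Oc2cc(OC)c(OC)c(OC)c2)c(OC)c1O[Si](C)(C)C(C)(C)C | intermediate
13 | tert-butyl(dimethyl)[2,4,6-trimethoxy-3-(3,4,5-trimethoxyphenoxy)phenoxy]silane | COc1cc(OC)c(Oc2cc(OC)c(OC)c(OC)c2)c(OC)c1O[Si](C)(C)C(C)(C)C | intermediate
14 | 2,4,6-trimethoxy-3-(3,4,5-trimethoxyphenoxy)phenol | COc1cc(OC)c(Oc2cc(OC)c(OC)c(OC)c2)c(OC)c1O | intermediate
15 | 3-bromo-4,5-dimethoxybenzaldehyde | COc1cc(C=O)cc(Br)c1OC | starting material
16 | 3,4-dimethoxy-5-[2,4,6-trimethoxy-3-(3,4,5-trimethoxyphenoxy)phenoxy]benzaldehyde | COc1cc(C=O)cc(Oc2c(OC)cc(OC)c(Oc3cc(OC)c(OC)c(OC)c3)c2OC)c1OC | intermediate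
17 | 3,4-dimethoxy-5-[2,4,6-trimethoxy-3-(3,4,5-trimethoxyphenoxy)phenoxy]phenyl formate (not isolated) | COc1cc(OC=O)cc(Oc2c(OC)cc(OC)c(Oc3cc(OC)c(OC)c(OC)c3)c2OC)c1OC | intermediate
18 | 3,4-dimethoxy-5-[2,4,6-trimethoxy-3-(3,4,5-trimethoxyphenoxy)phenoxy]phenol | COc1cc(O)cc(Oc2c(OC)cc(OC)c(Oc3cc(OC)c(OC)c(OC)c3)c2OC)c1OC | intermediate
19 | 2-iodo-1,3,5-trimethoxybenzene | COc1cc(OC)c(I)c(OC)c1 | starting material
20 | 1,3,5-trimethoxy-2-{3,4-dimethoxy-5-[2,4,6-trimethoxy-3-(3,4,5-trimethoxyphenoxy)phenoxy]phenoxy}benzene | COc1cc(OC)c(Oc2cc(OC)c(OC)c(Oc3c(OC)cc(OC)c(Oc4cc(OC)c(OC)c(OC)c4)c3OC)c2)c(OC)c1 | intermediate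
21 | 2-{3,4-dihydroxy-5-[2,4,6-trihydroxy-3-(3,4,5-trihydroxyphenoxy)phenoxy]phenoxy}benzene-1,3,5-triol | Oc1cc(O)c(Oc2cc(O)c(O)c(Oc3c(O)cc(O)c(Oc4cc(O)c(O)c(O)c4)c3O)c2)c(O)c1 | target

## Step count and risks

Total step count: 10. Longest linear sequence: 10 steps (1 to 21; compounds 3, 6, 15 and 19 enter as purchased pieces).

Steps least certain to work:

**Step 4 (key step).**
- **Risk:** The ketene 10 may be consumed before it cyclises, either by electrophilic attack on the electron-rich ortho carbon of ring D or by intermolecular capture. The electron-rich product may also be lost to oxidation. An aryloxy group on the ketene carbon is not a charted substituent for this ring expansion.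
- **Fallback:** This sets out from 3, comes back at 14, and gives up the de novo construction of ring C. Purchased 2,4,6-trimethoxybenzaldehyde is brominated (NBS, MeCN, 0 °C) to 3-bromo-2,4,6-trimethoxybenzaldehyde F1. Copper-catalysed coupling of 3 with F1 (CuI, picolinic acid, K3PO4, DMSO) gives 2,4,6-trimethoxy-3-(3,4,5-trimethoxyphenoxy)benzaldehyde F2. Baeyer–Villiger oxidation with mCPBA gives 2,4,6-trimethoxy-3-(3,4,5-trimethoxyphenoxy)phenyl formate F3, and methanolysis gives 14. This reaches 14 in three steps, against six by the squarate route.

**Step 3.**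
- **Risk:** Addition may occur at the other carbonyl, or conjugate addition–elimination may expel the aryloxide. The electronic difference between a methoxy and an aryloxy donor is moderate, and aryloxide is a good leaving group.
- **Fallback:** This sets out from 2 (with 3 and 7) and comes back at 9. Both chlorides of 2 are displaced by 3 (2 equiv, iPr2NEt) to give the symmetrical 3,4-bis(3,4,5-trimethoxyphenoxy)cyclobut-3-ene-1,2-dione F4, whose carbonyls are equivalent. Addition of 7 gives the lithium alkoxide adduct F5, which is silylated in the flask to 4-[(tert-butyldimethylsilyl)oxy]-4-(1-methoxyvinyl)-2,3-bis(3,4,5-trimethoxyphenoxy)cyclobut-2-en-1-one F6. NaOMe in MeOH/THF at −20 °C then exchanges only the aryloxy group on the β-carbon of the enone (vinylogous transesterification by addition–elimination). The α-aryloxy group cannot leave, so 9 is obtained with its regiochemistry fixed by the enone.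

**Step 7.**
- **Risk:** Slow C–O bond formation at a phenol flanked by two methoxy groups leaves time for hydrodebromination of 15 and for oxidative decay of the phenoxide.
- **Fallback:** This sets out from 14 and comes back at 16, using metal-free aryl transfer from trivalent iodine, which tolerates ortho substitution on both partners. Purchased 3-iodo-4,5-dimethoxybenzaldehyde is oxidised (mCPBA, TsOH·H2O, MeCN) and captured with 1,3,5-trimethoxybenzene to give (5-formyl-2,3-dimethoxyphenyl)(2,4,6-trimethoxyphenyl)iodonium tosylate F7. Treatment of 14 with F7 and K2CO3 in toluene at 50 °C should transfer the less electron-rich formyl-bearing aryl group to oxygen and give 16; the iodoarene released is 19.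

**Step 9.**
- **Risk:** Sluggish oxidative addition of the doubly ortho-substituted, electron-rich iodide and its hydrodeiodination may stall the coupling.
- **Fallback:** This sets out from 18 and comes back at 21. Nucleophilic aromatic substitution of 18 on 4-fluoro-3,5-dimethoxybenzaldehyde (a catalogue building block; K2CO3, DMF, 120 °C) gives 4-{3,4-dimethoxy-5-[2,4,6-trimethoxy-3-(3,4,5-trimethoxyphenoxy)phenoxy]phenoxy}-3,5-dimethoxybenzaldehyde F8. Baeyer–Villiger oxidation gives the aryl formate F9, and methanolysis gives 4-{3,4-dimethoxy-5-[2,4,6-trimethoxy-3-(3,4,5-trimethoxyphenoxy)phenoxy]phenoxy}-3,5-dimethoxyphenol F10. BBr3 then cleaves the ten methyl ethers of F10 to 21.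

**Step 10.**
- **Risk:** Cleavage of eleven methyl ethers may stop short, since boron chelates on neighbouring oxygens slow the later cleavages, and the free polyphenol may oxidise during isolation.
- **Fallback:** This sets out from 20 and comes back at 21 through a protecting-group exchange. The crude BBr3 product is peracetylated (Ac2O, pyridine) to the undeca-O-acetate of the target F11, which is stable to air and silica and can be freed from partly methylated material. Acid-catalysed methanolysis under argon (AcCl in MeOH) then releases 21.

## Further compounds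

F1 | step 4 | 3-bromo-2,4,6-trimethoxybenzaldehyde | COc1cc(OC)c(Br)c(OC)c1C=O
F2 | step 4 | 2,4,6-trimethoxy-3-(3,4,5-trimethoxyphenoxy)benzaldehyde | COc1cc(OC)c(Oc2cc(OC)c(OC)c(OC)c2)c(OC)c1C=O
F3 | step 4 | 2,4,6-trimethoxy-3-(3,4,5-trimethoxyphenoxy)phenyl formate | COc1cc(OC)c(Oc2cc(OC)c(OC)c(OC)c2)c(OC)c1OC=O
F4 | step 3 | 3,4-bis(3,4,5-trimethoxyphenoxy)cyclobut-3-ene-1,2-dione | COc1cc(OC2=C(Oc3cc(OC)c(OC)c(OC)c3)C(=O)C2=O)cc(OC)c1OC
F5 | step 3 | lithium 1-(1-methoxyvinyl)-4-oxo-2,3-bis(3,4,5-trimethoxyphenoxy)cyclobut-2-en-1-olate (racemic) | COC(=C)C1([O-])C(Oc2cc(OC)c(OC)c(OC)c2)=C(Oc2cc(OC)c(OC)c(OC)c2)C1=O.[Li+]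
F6 | step 3 | 4-[(tert-butyldimethylsilyl)oxy]-4-(1-methoxyvinyl)-2,3-bis(3,4,5-trimethoxyphenoxy)cyclobut-2-en-1-one (racemic) | COC(=C)C1(O[Si](C)(C)C(C)(C)C)C(Oc2cc(OC)c(OC)c(OC)c2)=C(Oc2cc(OC)c(OC)c(OC)c2)C1=O
F7 | step 7 | (5-formyl-2,3-dimethoxyphenyl)(2,4,6-trimethoxyphenyl)iodonium 4-methylbenzenesulfonate | COc1cc(C=O)cc([I+]c2c(OC)cc(OC)cc2OC)c1OC.Cc1ccc(S(=O)(=O)[O-])cc1
F8 | step 9 | 4-{3,4-dimethoxy-5-[2,4,6-trimethoxy-3-(3,4,5-trimethoxyphenoxy)phenoxy]phenoxy}-3,5-dimethoxybenzaldehyde | COc1cc(C=O)cc(OC)c1Oc1cc(OC)c(OC)c(Oc2c(OC)cc(OC)c(Oc3cc(OC)c(OC)c(OC)c3)c2OC)c1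
F9 | step 9 | 4-{3,4-dimethoxy-5-[2,4,6-trimethoxy-3-(3,4,5-trimethoxyphenoxy)phenoxy]phenoxy}-3,5-dimethoxyphenyl formate | COc1cc(OC=O)cc(OC)c1Oc1cc(OC)c(OC)c(Oc2c(OC)cc(OC)c(Oc3cc(OC)c(OC)c(OC)c3)c2OC)c1
F10 | step 9 | 4-{3,4-dimethoxy-5-[2,4,6-trimethoxy-3-(3,4,5-trimethoxyphenoxy)phenoxy]phenoxy}-3,5-dimethoxyphenol | COc1cc(O)cc(OC)c1Oc1cc(OC)c(OC)c(Oc2c(OC)cc(OC)c(Oc3cc(OC)c(OC)c(OC)c3)c2OC)c1
F11 | step 10 | undeca-O-acetate of the target (every hydroxyl of 21 as its acetate) | CC(=O)Oc1cc(OC(C)=O)c(Oc2cc(OC(C)=O)c(OC(C)=O)c(Oc3c(OC(C)=O)cc(OC(C)=O)c(Oc4cc(OC(C)=O)c(OC(C)=O)c(OC(C)=O)c4)c3OC(C)=O)c2)c(OC(C)=O)c1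
A1 | alternative 1 | 5-methoxy-2-{3,4-dimethoxy-5-[2,4,6-trimethoxy-3-(3,4,5-trimethoxyphenoxy)phenoxy]phenoxy}benzene-1,3-diol (nona-O-methyl ether, A3–OH and A5–OH free) | COc1cc(O)c(Oc2cc(OC)c(OC)c(Oc3c(OC)cc(OC)c(Oc4cc(OC)c(OC)c(OC)c4)c3OC)c2)c(O)c1
A2 | alternative 1 | 4-methoxy-6-({3,4-dimethoxy-5-[2,4,6-trimethoxy-3-(3,4,5-trimethoxyphenoxy)phenoxy]phenoxy}methyl)-2H-pyran-2-one | COC1=CC(=O)OC(COc2cc(OC)c(OC)c(Oc3c(OC)cc(OC)c(Oc4cc(OC)c(OC)c(OC)c4)c3OC)c2)=C1
A3 | alternative 1 | 6-(bromomethyl)-4-methoxy-2H-pyran-2-one | COC1=CC(=O)OC(CBr)=C1
A4 | alternative 2 | 2-methoxy-5-(2,4,6-trimethoxyphenoxy)-3-[2,4,6-trimethoxy-3-(3,4,5-trimethoxyphenoxy)phenoxy]phenol (deca-O-methyl ether, B3–OH free) | COc1cc(OC)cc(OC)c1Oc1cc(O)c(OC)c(Oc2c(OC)cc(OC)c(Oc3cc(OC)c(OC)c(OC)c3)c2OC)c1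
A5 | alternative 2 | 4-methoxy-3-[2,4,6-trimethoxy-3-(3,4,5-trimethoxyphenoxy)phenoxy]cyclobut-2-en-1-one (racemic) | COC1C(=O)C=C1Oc1c(OC)cc(OC)c(Oc2cc(OC)c(OC)c(OC)c2)c1OC
A6 | alternative 2 | 2-(ethynyloxy)-1,3,5-trimethoxybenzene | C#COc1c(OC)cc(OC)cc1OC
A7 | alternative 3 | 4-{3-[4,6-dihydroxy-2-methoxy-3-(3,4,5-trimethoxyphenoxy)phenoxy]-4,5-dimethoxyphenoxy}-3,5-dimethoxyphenol (octa-O-methyl ether, A1–OH, C2–OH and C4–OH free) | COc1cc(O)cc(OC)c1Oc1cc(OC)c(OC)c(Oc2c(O)cc(O)c(Oc3cc(OC)c(OC)c(OC)c3)c2OC)c1
A8 | alternative 3 | trialdehyde corresponding to A7, with formyl groups in place of the hydroxyls on A1, C2 and C4 | COc1cc(C=O)cc(OC)c1Oc1cc(OC)c(OC)c(Oc2c(C=O)cc(C=O)c(Oc3cc(OC)c(OC)c(OC)c3)c2OC)c1
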